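# Total synthesis of ketoemblide

**Retrosynthetic overview**
1. The 14-membered carbocycle is closed last, by intramolecular enolate alkylation (C5–C6) of the methyl ketone with a 2-(bromomethyl)dienoate. The Z-dienoate is already in place.
2. The acyclic precursor comes from a Negishi coupling (C12–C13) of two halves of similar size: an α-bromo unsaturated ε-lactone and an alkylzinc bearing the dienoate chain.
3. The 7-membered lactone is formed first, by RCM. Its quaternary carbinol carbon (C8) comes from Sharpless AE of methallyl alcohol.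
4. The diene is built by syn-carbocupration of an ynoate, which sets the C1=C2 geometry, followed by a Still–Gennari olefination, which sets the Z geometry at C3=C4.

**Assumption:** C8 is (S), and the diene geometry is as in the SMILES (ester cis to C2, iPr trans to C3). Sharpless AE with D-(–)-DET gives the (R)-epoxy alcohol in ≥90% ee.

---

**Step 1**
Reactants: 1 methallyl alcohol (2-methylprop-2-en-1-ol)
Product: 2 (R)-2-methylglycidol, [(2R)-2-methyloxiran-2-yl]methanol
Conditions: Ti(OiPr)4 (10 mol%), D-(–)-DET (12 mol%), TBHP, 3 Å MS, CH2Cl2, –20 °C; crude product used directly (volatile, water-soluble)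
Reagents that add atoms: tert-butyl hydroperoxide, CC(C)(C)OO (supplies the epoxide O)
Why: Sharpless asymmetric epoxidation, in which the D-tartrate delivers oxygen to the top face of the allylic alcohol and sets the configuration of the future C8.

**Step 2**
Reactants: 2
Product: 3 tert-butyldimethyl{[(2S)-2-methyloxiran-2-yl]methoxy}silane
Conditions: TBSCl, imidazole, CH2Cl2, 0 °C → rt
Reagents that add atoms: TBSCl, CC(C)(C)[Si](C)(C)Cl
Why: Silylation of the primary alcohol; the descriptor changes from R to S only because Si outranks C in CIP priority, and the geometry is unchanged.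

**Step 3**
Reactants: 3
Product: 4 (2S)-1-(TBSO)-2-methylhex-5-en-2-ol
Conditions: allylMgBr (2 equiv), CuI (10 mol%), THF, –40 → 0 °C
Reagents that add atoms: allylmagnesium bromide, C=CC[Mg]Br
Why: Cu-catalysed Grignard opening of the epoxide occurs at the unhindered CH2 (becoming C9) and leaves the quaternary C–O bond intact, so the configuration at C8 is retained.

**Step 4**
Reactants: 4; 5 acryloyl chloride
Product: 6 (2S)-1-(TBSO)-2-methylhex-5-en-2-yl acrylate
Conditions: iPr2NEt, DMAP (cat.), BHT, CH2Cl2, 0 °C → rt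
Reagents that add atoms: none
Why: DMAP-catalysed acylation of the tertiary alcohol makes the RCM precursor, with no change at the stereocentre.

**Step 5**
Reactants: 6
Product: 7 (7S)-7-[(TBSO)methyl]-7-methyl-6,7-dihydrooxepin-2(5H)-one
Conditions: Hoveyda–Grubbs II (5 mol%), Ti(OiPr)4 (0.3 equiv), CH2Cl2 (5 mM), 40 °C
Reagents that add atoms: none
Why: Ring-closing metathesis, helped by the gem-disubstituted quaternary carbon, forms the cis-C11=C12 enoate of the 7-membered lactone and releases ethylene.

**Step 6**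
Reactants: 7
Product: 8 (7S)-3-bromo-7-[(TBSO)methyl]-7-methyl-6,7-dihydrooxepin-2(5H)-one
Conditions: Br2, CH2Cl2, 0 °C; then Et3N, rt
Reagents that add atoms: bromine, BrBr
Why: Bromination gives the 2,3-dibromide, and E1cB loss of HBr with Et3N delivers the α-bromoenoate (the Negishi partner).

**Step 7**
Reactants: 8
Product: 9 (7S)-3-bromo-7-(hydroxymethyl)-7-methyl-6,7-dihydrooxepin-2(5H)-one
Conditions: HF·pyridine, pyridine, THF, 0 °C → rt
Reagents that add atoms: none
Why: Acidic fluoride removes the neopentyl TBS group without the basic conditions that would risk acyl migration or lactone opening.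

**Step 8**
Reactants: 9
Product: 10 (7S)-3-bromo-7-methyl-2-oxo-2,5,6,7-tetrahydrooxepine-7-carbaldehyde
Conditions: Dess–Martin periodinane, NaHCO3, CH2Cl2, rt
Reagents that add atoms: none
Why: Mild oxidation; the α-carbon is quaternary, so the aldehyde cannot epimerise.

**Step 9**
Reactants: 10
Product: 11 (7S)-3-bromo-7-(1-hydroxyethyl)-7-methyl-6,7-dihydrooxepin-2(5H)-one (carbinol epimers)
Conditions: MeTi(OiPr)3, THF, –78 → 0 °C
Reagents that add atoms: methyltitanium triisopropoxide, C[Ti](OC(C)C)(OC(C)C)OC(C)C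
Why: Reetz methyl-titanium addition is chemoselective for the aldehyde over the lactone and the vinyl bromide, and the new carbinol stereocentre is destroyed in the next step.

**Step 10**
Reactants: 11
Product: 12 (7S)-7-acetyl-3-bromo-7-methyl-6,7-dihydrooxepin-2(5H)-one
Conditions: Dess–Martin periodinane, NaHCO3, CH2Cl2, rt
Reagents that add atoms: none
Why: Oxidation of the secondary alcohol gives the methyl ketone (C6–C7), and C8 is untouched.

**Step 11**
Reactants: 13 but-3-yn-1-ol
Product: 14 tert-butyl(but-3-yn-1-yloxy)dimethylsilane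
Conditions: TBSCl, imidazole, DMF, rt
Reagents that add atoms: TBSCl, CC(C)(C)[Si](C)(C)Cl
Why: Protection of the alcohol before the alkyne is lithiated.

**Step 12**
Reactants: 14
Product: 15 ethyl 5-(TBSO)pent-2-ynoate
Conditions: n-BuLi, THF, –78 °C; then ClCO2Et
Reagents that add atoms: ethyl chloroformate, CCOC(=O)Cl
Why: Alkynyl-lithium acylation gives the ynoate that will carry C3 (ester carbon), C2 and C1.

**Step 13**
Reactants: 15
Product: 16 ethyl (2E)-5-(TBSO)-3-isopropylpent-2-enoate
Conditions: iPrMgBr, CuBr·SMe2, THF/Me2S, –40 °C to form the cuprate; add 15 at –78 °C; quench with AcOH/THF at –78 °C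
Reagents that add atoms: isopropylmagnesium bromide, CC(C)[Mg]Br
Why: Syn-carbocupration of the ynoate puts iPr on C1 and H on C2 cis to it, so the ester is trans to iPr, which fixes the C1=C2 geometry.

**Step 14**
Reactants: 16
Product: 17 (2E)-5-(TBSO)-3-isopropylpent-2-en-1-ol
Conditions: DIBAL-H (2.5 equiv), CH2Cl2, –78 °C
Reagents that add atoms: none
Why: 1,2-Reduction of the ester to the allylic alcohol, leaving the alkene geometry and the TBS ether intact.

**Step 15**
Reactants: 17
Product: 18 (2E)-5-(TBSO)-3-isopropylpent-2-enal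
Conditions: MnO2 (10 equiv), CH2Cl2, rt
Reagents that add atoms: none
Why: Chemoselective oxidation of the allylic alcohol to the enal (C3 aldehyde).

**Step 16**
Reactants: 19 methyl bromoacetate
Product: 20 methyl 2-[bis(2,2,2-trifluoroethoxy)phosphoryl]acetate
Conditions: P(OCH2CF3)3, neat, 110–120 °C, CF3CH2Br distilled off
Reagents that add atoms: tris(2,2,2-trifluoroethyl) phosphite, FC(F)(F)COP(OCC(F)(F)F)OCC(F)(F)F
Why: Michaelis–Arbuzov reaction gives the Still–Gennari phosphonoacetate.

**Step 17**
Reactants: 20; 21 formaldehyde (as paraformaldehyde)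
Product: 22 methyl 2-[bis(2,2,2-trifluoroethoxy)phosphoryl]-3-hydroxypropanoate
Conditions: (CH2O)n, K2CO3 (10 mol%), THF, 0 → 25 °C, short reaction time
Reagents that add atoms: none
Why: Base-catalysed hydroxymethylation of the acidic phosphonoacetate methylene installs the future C5.

**Step 18**
Reactants: 22
Product: 23 methyl 3-(TBDPSO)-2-[bis(2,2,2-trifluoroethoxy)phosphoryl]propanoate
Conditions: TBDPSCl, imidazole, DMF, rt
Reagents that add atoms: TBDPSCl, CC(C)(C)[Si](c1ccccc1)(c1ccccc1)Cl
Why: A TBDPS ether that survives the later selective removal of the C13 TBS group.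

**Step 19**
Reactants: 18; 23
Product: 24 methyl (2Z,4E)-7-(TBSO)-2-[(TBDPSO)methyl]-5-isopropylhepta-2,4-dienoate
Conditions: KHMDS, 18-crown-6, THF, –78 °C
Reagents that add atoms: none
Why: Still–Gennari olefination, under kinetic control with the electron-poor phosphonate, gives the Z-trisubstituted enoate in which C2 is cis to the ester (C3=C4), while the E C1=C2 bond is retained.

**Step 20**
Reactants: 24
Product: 25 methyl (2Z,4E)-7-hydroxy-2-[(TBDPSO)methyl]-5-isopropylhepta-2,4-dienoate
Conditions: HF·pyridine, pyridine, THF, 0 °C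
Reagents that add atoms: none
Why: The primary TBS ether is cleaved selectively over the more hindered TBDPS ether.

**Step 21**
Reactants: 25
Product: 26 methyl (2Z,4E)-7-iodo-2-[(TBDPSO)methyl]-5-isopropylhepta-2,4-dienoate
Conditions: PPh3, imidazole, I2 (1.2 equiv each), Et2O/MeCN, 0 °C, dark
Reagents that add atoms: iodine, II
Why: Appel-type iodination gives the alkyl iodide, kept cold and dark to avoid I2-mediated Z/E isomerisation of the diene.

**Step 22**
Reactants: 26; 12
Product: 27 methyl (2Z,4E)-7-[(7S)-7-acetyl-7-methyl-2-oxo-2,5,6,7-tetrahydrooxepin-3-yl]-2-[(TBDPSO)methyl]-5-isopropylhepta-2,4-dienoate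
Conditions: Zn dust (TMSCl/BrCH2CH2Br activated), LiCl, THF, 40 °C to form RZnI from 26; then 12, Pd(PPh3)4 (5 mol%), THF, 40 °C
Reagents that add atoms: none (zinc is not retained)
Why: Negishi coupling joins the alkylzinc to the activated α-bromoenoate (C12–C13), and the ketone, esters, diene and silyl ether survive.

**Step 23**
Reactants: 27
Product: 28 methyl (2Z,4E)-7-[(7S)-7-acetyl-7-methyl-2-oxo-2,5,6,7-tetrahydrooxepin-3-yl]-2-(hydroxymethyl)-5-isopropylhepta-2,4-dienoate
Conditions: HF·pyridine, pyridine, THF, 0 → 25 °C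
Reagents that add atoms: none
Why: Acidic fluoride removes the TBDPS group without attacking the lactone or ketone.

**Step 24**
Reactants: 28
Product: 29 methyl (2E,4E)-2-(bromomethyl)-7-[(7S)-7-acetyl-7-methyl-2-oxo-2,5,6,7-tetrahydrooxepin-3-yl]-5-isopropylhepta-2,4-dienoate
Conditions: CBr4, PPh3, CH2Cl2, 0 °C, 1 h; used immediately
Reagents that add atoms: carbon tetrabromide, BrC(Br)(Br)Br
Why: Appel bromination under neutral conditions gives the reactive allylic bromide without isomerising the diene.

**Step 25**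
Reactants: 29
Product: 30 ketoemblide (target)
Conditions: KHMDS (3 equiv), THF, –78 → –40 °C; 29 added by syringe pump over 8 h (final ~1 mM)
Reagents that add atoms: none
Why: Intramolecular enolate alkylation (SN2), where the only enolisable site is the CH3 because C8 is quaternary, closes the 14-membered ring at C5–C6 and creates no new stereocentre.

---

## Compound list

| No. | Name | SMILES | Role |
|---|---|---|---|
| 1 | 2-methylprop-2-en-1-ol | C=C(C)CO | starting material |
| 2 | (2R)-(2-methyloxiran-2-yl)methanol | C[C@@]1(CO)CO1 | intermediate |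
| 3 | TBS ether of 2, (2S) | C[C@@]1(CO[Si](C)(C)C(C)(C)C)CO1 | intermediate |
| 4 | (2S)-1-(TBSO)-2-methylhex-5-en-2-ol | C=CCC[C@](C)(O)CO[Si](C)(C)C(C)(C)C | intermediate |
| 5 | acryloyl chloride | C=CC(=O)Cl | starting material |
| 6 | (2S)-1-(TBSO)-2-methylhex-5-en-2-yl acrylate | C=CCC[C@](C)(OC(=O)C=C)CO[Si](C)(C)C(C)(C)C | intermediate |
| 7 | (7S)-7-[(TBSO)methyl]-7-methyl-6,7-dihydrooxepin-2(5H)-one | C[C@@]1(CO[Si](C)(C)C(C)(C)C)CCC=CC(=O)O1 | intermediate |
| 8 | (7S)-3-bromo analogue of 7 | C[C@@]1(CO[Si](C)(C)C(C)(C)C)CCC=C(Br)C(=O)O1 | intermediate |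
| 9 | (7S)-3-bromo-7-(hydroxymethyl)-7-methyl-6,7-dihydrooxepin-2(5H)-one | C[C@@]1(CO)CCC=C(Br)C(=O)O1 | intermediate |
| 10 | (7S)-3-bromo-7-formyl-7-methyl lactone | C[C@@]1(C=O)CCC=C(Br)C(=O)O1 | intermediate |
| 11 | (7S)-3-bromo-7-(1-hydroxyethyl)-7-methyl lactone (carbinol epimers) | C[C@@]1(C(C)O)CCC=C(Br)C(=O)O1 | intermediate |
| 12 | (7S)-7-acetyl-3-bromo-7-methyl-6,7-dihydrooxepin-2(5H)-one | C[C@@]1(C(C)=O)CCC=C(Br)C(=O)O1 | intermediate |
| 13 | but-3-yn-1-ol | C#CCCO | starting material |
| 14 | tert-butyl(but-3-yn-1-yloxy)dimethylsilane | C#CCCO[Si](C)(C)C(C)(C)C | intermediate |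
| 15 | ethyl 5-(TBSO)pent-2-ynoate | CCOC(=O)C#CCCO[Si](C)(C)C(C)(C)C | intermediate |
| 16 | ethyl (2E)-5-(TBSO)-3-isopropylpent-2-enoate | CCOC(=O)/C=C(\CCO[Si](C)(C)C(C)(C)C)C(C)C | intermediate |
| 17 | (2E)-5-(TBSO)-3-isopropylpent-2-en-1-ol | OC/C=C(\CCO[Si](C)(C)C(C)(C)C)C(C)C | intermediate |
| 18 | (2E)-5-(TBSO)-3-isopropylpent-2-enal | O=C/C=C(\CCO[Si](C)(C)C(C)(C)C)C(C)C | intermediate |
| 19 | methyl bromoacetate | COC(=O)CBr | starting material |
| 20 | methyl 2-[bis(2,2,2-trifluoroethoxy)phosphoryl]acetate | COC(=O)CP(=O)(OCC(F)(F)F)OCC(F)(F)F | intermediate |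
| 21 | formaldehyde (paraformaldehyde) | C=O | starting material |
| 22 | methyl 2-[bis(trifluoroethoxy)phosphoryl]-3-hydroxypropanoate | COC(=O)C(CO)P(=O)(OCC(F)(F)F)OCC(F)(F)F | intermediate |
| 23 | TBDPS ether of 22 | COC(=O)C(CO[Si](c1ccccc1)(c1ccccc1)C(C)(C)C)P(=O)(OCC(F)(F)F)OCC(F)(F)F | intermediate |
| 24 | methyl (2Z,4E)-7-(TBSO)-2-[(TBDPSO)methyl]-5-isopropylhepta-2,4-dienoate | COC(=O)/C(CO[Si](c1ccccc1)(c1ccccc1)C(C)(C)C)=C\C=C(\C(C)C)CCO[Si](C)(C)C(C)(C)C | intermediate |
| 25 | 7-hydroxy analogue of 24 | COC(=O)/C(CO[Si](c1ccccc1)(c1ccccc1)C(C)(C)C)=C\C=C(\C(C)C)CCO | intermediate |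
| 26 | 7-iodo analogue of 24 | COC(=O)/C(CO[Si](c1ccccc1)(c1ccccc1)C(C)(C)C)=C\C=C(\C(C)C)CCI | intermediate |
| 27 | Negishi product (TBDPS ether, acetyl lactone) | COC(=O)/C(CO[Si](c1ccccc1)(c1ccccc1)C(C)(C)C)=C\C=C(\C(C)C)CCC2=CCC[C@](C)(OC2=O)C(C)=O | intermediate |
| 28 | hydroxymethyl dienoate | COC(=O)/C(CO)=C\C=C(\C(C)C)CCC2=CCC[C@](C)(OC2=O)C(C)=O | intermediate |
| 29 | bromomethyl dienoate | COC(=O)/C(CBr)=C\C=C(\C(C)C)CCC2=CCC[C@](C)(OC2=O)C(C)=O | intermediate |
| 30 | ketoemblide | COC(=O)/C1=C\C=C(\C(C)C)CCC2=CCC[C@](C)(OC2=O)C(=O)CC1 | target |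

---

**Total steps:** 25. **Longest linear sequence:** 14 (steps 1–10, then 22–25).

**Three steps most likely to fail**
1. **Step 25, macro-enolate alkylation.**
   - Risks: oligomerisation, SN2′ attack or Z/E isomerisation of the allylic bromide, and a reversible Michael addition of the enolate to the lactone enoate.
   - Fallback: change the closure to C6–C7 by an intramolecular Fukuyama coupling. This uses the α-(2-silyloxyethyl) phosphonate in step 17 in place of the hydroxymethyl one, and an S-ethyl thioester at C7 in place of the acetyl group.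
2. **Step 19, Still–Gennari olefination.**
   - Risks: poor Z-selectivity with the α-silyloxymethyl phosphonate, and β-elimination of silanolate from the phosphonate carbanion.
   - Fallback: fix the geometry by cross-coupling instead of olefination, by Stille or Negishi coupling of a preformed (Z)-β-iodo-2-(silyloxymethyl)acrylate with a C2 vinyl partner.
3. **Step 5, RCM of the tertiary acrylate to the 7-membered lactone.**
   - Risk: failure of the tertiary acrylate to close.
   - Fallback: form the ring by intramolecular HWE instead. Convert the tertiary alcohol to its bis(trifluoroethyl)phosphonoacetate ester, ozonolyse the terminal alkene to the aldehyde, and close the cis-enoate lactone with base.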